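- Colleague, you ask for a quick number, and your hunch is that the last readings already hold it. I think they do, through one ratio.

in all of them: electrophile 10 mM
- Tuesday's: nucleophile 10 mM; buffer base 20 mM; buffer acid 0.50 mM; run made earlier
- Monday's: nucleophile 10 mM; buffer base 20 mM; buffer acid 0.75 mM; run made earlier
- Sunday's: nucleophile 15 mM; buffer base 20 mM; buffer acid 1 mM; run made earlier
- flask: nucleophile 10.0 mM; buffer base 20.0 mM; buffer acid 1.00 mM; time 6.0 h

| run | time / h | electrophile / % | target / % |
|---|---|---|---|
| Tuesday's | 0.250 | 93.1 | 8.1 |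
| Tuesday's | 0.667 | 85.0 | 13.3 |
| Tuesday's | 1.33 | 76.4 | 18.7 |
| Tuesday's | 2.00 | 71.3 | 20.7 |
| Tuesday's | 3.00 | 65.4 | 22.0 |
| Tuesday's | 4.00 | 61.6 | 20.9 |
| Tuesday's | 5.00 | 59.5 | 18.0 |
| Monday's | 0.250 | 93.0 | 5.9 |
| Monday's | 0.667 | 86.6 | 13.7 |
| Monday's | 1.33 | 77.1 | 17.2 |
| Monday's | 2.00 | 72.6 | 20.9 |
| Monday's | 3.00 | 66.0 | 22.6 |
| Monday's | 4.00 | 61.5 | 20.2 |
| Monday's | 5.00 | 61.8 | 18.5 |
| Sunday's | 0.417 | 87.3 | 13.0 |
| Sunday's | 1.33 | 67.3 | 26.4 |
| Sunday's | 2.00 | 59.2 | 30.5 |
| Sunday's | 3.00 | 50.3 | 30.5 |
| Sunday's | 5.00 | 43.9 | 27.0 |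

(each reading ± 1 percentage point)

- what was read earlier has a scatter of 1 percentage point, one standard deviation
- the earlier runs do not show the pH; that part of a forecast is a guess

* part of the electrophile that has reacted at 6.0 h
* pH of the solution at 6.0 h

- My ratio is the yield on the nucleophile: electrophile reacted per nucleophile charged, both as fractions, at the last reading.
- Tuesday's run gives 0.405, Monday's 0.382 and Sunday's 0.374. Their mean is 0.387.
- Sunday's run has 1.50 times the nucleophile of Tuesday's run and has reacted 1.39 times the electrophile. Sunday's run also holds more buffer acid, 1 mM against 0.50 mM, so the two settings are not separated here, but I let conversion follow the nucleophile charge.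
- The flask's charges then put 38.7% reacted at 5.00 h. Tuesday's last hour added 2.1 percentage points, so I commit to 40.8%, with each reading scattered by 1 point.
- The readings do not show the pH, so there I can only guess.
- The forecast says 41% and pH 7.3, with the words “This looks like reversal or inhibition building as acid is released”.
- The flask gives 41.0% reacted, at pH 7.21.

    electrophile + nucleophile → acid + target + leaving group (k = 0.00790 L mol⁻¹ s⁻¹)
    protonated nucleophile ⇌ nucleophile + acid, settled at all times (K = 1.00 × 10⁻⁸ M)
    target → over-reaction product (k = 6.70 × 10⁻⁵ s⁻¹)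
    buffer acid ⇌ buffer base + acid, settled at all times (K = 7.90 × 10⁻⁵ M)

- The electrophile and nucleophile react early: at 3.00 h the flask has 81% of this step's turnover up to 6.0 h behind it, with 23.5% of the nucleophile still free. At 6.0 h the flask has 8.2% of its nucleophile free against 59% of its electrophile; the nucleophile is the limiting reagent here, and the electrophile's half-life by that step is then 30 h, long against 6.0 h. Beside that free part, the flask's nucleophile charge stands as 41.0% reacted and 50.8% protonated nucleophile, and the flask's ratio at 6.0 h is 0.410. A neighbour flask with 0.250 equiv of nucleophile should reach 9.68% by my ratio, which belongs to 5.00 h; at 6.0 h it gives 7.36%.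

The readings were generated by integration for substances that don't exist; scatter was added.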